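**Assumptions (one line each)**
- (R)-(+)-Limonene carries C1 of the target, with the same spatial arrangement and descriptor (R).
- The macrocycle set up by C1 is assumed to relay facial selectivity to C8/C9 (pinacol closure) and to the four epoxide-derived centres. Diastereomers, where formed, are separated chromatographically.

## Retrosynthetic overview
1. Target ⇐ late allylic oxidation of the isopropenyl methyl group (C17) to CO2H (SeO2, MnO2, NaClO2) ⇐ THF-triol-acetate **19**.
2. The cis-THF (C5–O–C8), C4-OH and the anti C12/C13 diol come from one acid-promoted epoxide opening of bis-epoxide **16**. Both epoxides derive from E-alkenes and are opened with inversion, which gives the anti relationships.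
3. **16** ⇐ E,E-diene diol **14** ⇐ SmI2 macrocyclic pinacol closure at C8–C9 of keto-aldehyde **13**. This is the only carbocycle-forming step, and the THF forms afterwards.
4. **13** ⇐ two [3,3] Claisen rearrangements. A Saucy–Marbet Claisen forms C6–C7 and the E-C4=C5 alkene. A vinyl-ether Claisen forms C10–C11 and the E-C12=C13 alkene. Both operate on allylic alcohols built from (R)-limonene-derived keto-aldehyde **3**.
5. Ring order: the 14-membered carbocycle first (step 9), then the THF (step 12).

## Forward route

**Step 1**
Reactants: **1** (R)-(+)-limonene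
Product: **2** (4R)-limonene 1,2-epoxide (cis/trans mixture at the epoxide)
Conditions: mCPBA (1.0 equiv), NaHCO3, CH2Cl2, 0 °C
Reagents that add atoms: mCPBA, OOC(=O)c1cccc(Cl)c1
Why: Prilezhaev epoxidation is selective for the electron-rich trisubstituted ring alkene over the isopropenyl group; the C4 stereocentre is untouched and the epoxide diastereomers converge later.

**Step 2**
Reactants: **2**
Product: **3** (R)-3-(prop-1-en-2-yl)-6-oxoheptanal
Conditions: H5IO6, THF/Et2O, rt
Reagents that add atoms: water, O; H5IO6 is the oxidant, O=I(O)(O)(O)(O)O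
Why: The epoxide hydrolyses to the diol, and periodate glycol cleavage (Malaprade) gives the keto-aldehyde without touching the isopropenyl group or the C1 stereocentre.

**Step 3**
Reactants: **3**, **4** isopropenylmagnesium bromide
Product: **5** (5R)-7-hydroxy-8-methyl-5-(prop-1-en-2-yl)non-8-en-2-one (C13 epimeric mixture)
Conditions: **4** (1.05 equiv), THF, −78 °C
Reagents that add atoms: isopropenylmagnesium bromide, C=C(C)[Mg]Br
Why: Grignard addition is chemoselective for the aldehyde over the methyl ketone at low temperature. The new C13 carbinol is unselective, but the Claisen in step 8 destroys it.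

**Step 4**
Reactants: **5**
Product: **6** the TBDPS ether of **5**
Conditions: TBDPSCl, imidazole, DMAP, DMF, rt
Reagents that add atoms: TBDPSCl, CC(C)(C)[Si](Cl)(c1ccccc1)c1ccccc1
Why: The secondary allylic alcohol is masked so that only the tertiary allylic alcohol formed next undergoes the acid-promoted Claisen (the silyl group is acid-robust at 110 °C).

**Step 5**
Reactants: **6**, **7** vinylmagnesium bromide
Product: **8** tertiary allylic alcohol (vinyl adduct at the C4 ketone; C4 epimeric mixture)
Conditions: **7**, anhydrous CeCl3, THF, −78 °C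
Reagents that add atoms: vinylmagnesium bromide, C=C[Mg]Br
Why: Organocerium addition to the enolisable methyl ketone gives the linalool-type tertiary allylic alcohol; the C4 epimers converge at the next step because C4 becomes sp2.

**Step 6**
Reactants: **8**, **9** 2-methoxypropene
Product: **10** (E)-C4=C5 methyl ketone, TBDPS-protected (C8 methyl ketone)
Conditions: **9** (excess), cat. PPTS, PhMe, 110 °C sealed tube; Z isomer removed on AgNO3-silica
Reagents that add atoms: 2-methoxypropene, COC(C)=C
Why: Saucy–Marbet ([3,3] Claisen) of the mixed enol ether forms C6–C7 and the C4=C5 alkene, and installs the C8 methyl ketone directly; the E isomer is major by the chair transition state.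

**Step 7**
Reactants: **10**
Product: **11** free allylic alcohol at C13
Conditions: TBAF, THF, rt
Reagents that add atoms: none
Why: Fluoride removes the TBDPS group and leaves the ketone and alkenes intact.

**Step 8**
Reactants: **11**, **12** ethyl vinyl ether
Product: **13** (E,E)-keto-aldehyde (C9 aldehyde, C8 methyl ketone)
Conditions: Hg(OAc)2 (cat.), **12** (excess), 35 °C; then PhMe, 160 °C sealed tube
Reagents that add atoms: ethyl vinyl ether, C=COCC
Why: Hg(II) transvinylation gives the allyl vinyl ether, and the [3,3] Claisen forms C10–C11 and delivers the aldehyde. The secondary allylic alcohol with a 1,1-disubstituted alkene gives the E-trisubstituted C12=C13 alkene through an equatorial-R chair, so the C13 epimers converge.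

**Step 9**
Reactants: **13**
Product: **14** 14-membered (E,E)-diene diol, 8R,9S
Conditions: SmI2 (3 equiv), t-BuOH (2 equiv), THF, 0.002 M, syringe-pump addition, 0 °C
Reagents that add atoms: none (H from t-BuOH)
Why: An intramolecular Sm(II) ketyl–ketone pinacol coupling closes the ring at C8–C9 and sets both carbinols. The anti (erythro) diol is favoured by the macrocycle conformation that C1 imposes.

**Step 10**
Reactants: **14**
Product: **15** C9-OTBS ether
Conditions: TBSCl, imidazole, DMF, 0 °C
Reagents that add atoms: TBSCl, CC(C)(C)[Si](C)(C)Cl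
Why: The secondary C9-OH is silylated selectively over the tertiary C8-OH. This blocks a competing C9–O–C12 ring closure later and leaves C8-OH free as the THF oxygen.

**Step 11**
Reactants: **15**
Product: **16** bis-epoxide (4R,5R,12R,13R; trans-epoxides)
Conditions: mCPBA (2.1 equiv), NaHCO3, CH2Cl2, −20 °C
Reagents that add atoms: mCPBA, OOC(=O)c1cccc(Cl)c1
Why: Prilezhaev epoxidation of the two E-trisubstituted alkenes (faster than the isopropenyl) gives trans-epoxides. Peripheral-face attack on the preferred macrocycle conformer is expected to give the required faces.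

**Step 12**
Reactants: **16**
Product: **17** cis-THF triol, C9-OTBS (4R,5S,8R,12S,13R)
Conditions: CSA (0.2 equiv), MeCN/H2O 9:1, 0 °C → rt
Reagents that add atoms: water, O
Why: The C8 tertiary OH opens the 4,5-epoxide in a 5-exo fashion with inversion at C5, and the epoxide oxygen becomes the C4 tertiary OH. The 12,13-epoxide is opened at tertiary C12 by water with inversion, giving the anti diol. Both openings invert one centre of a trans-epoxide, so the E-alkenes translate into the anti (erythro) relationships of the target.

**Step 13**
Reactants: **17**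
Product: **18** C13 acetate
Conditions: Ac2O, pyridine, DMAP (cat.), CH2Cl2, 0 °C
Reagents that add atoms: Ac2O, CC(=O)OC(C)=O
Why: Only the C13 secondary OH is acetylated; the two tertiary alcohols and the C9 silyl ether are unreactive.

**Step 14**
Reactants: **18**
Product: **19** isopropenyl THF-triol acetate
Conditions: TBAF/AcOH (1:1), THF, rt
Reagents that add atoms: none
Why: Buffered fluoride removes the TBS group while avoiding acetyl migration or cleavage.

**Step 15**
Reactants: **19**
Product: **20** allylic alcohol (C17-OH)
Conditions: SeO2 (0.3 equiv), TBHP, CH2Cl2, rt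
Reagents that add atoms: SeO2, O=[Se]=O (TBHP is the co-oxidant)
Why: Riley allylic oxidation of the isopropenyl group (now the only alkene): ene reaction then [2,3] shift gives the symmetric 2-substituted allylic alcohol.

**Step 16**
Reactants: **20**
Product: **21** α-methylene aldehyde (enal)
Conditions: MnO2 (excess), CH2Cl2, rt
Reagents that add atoms: none
Why: MnO2 oxidises only the allylic alcohol; the C9 secondary and the tertiary alcohols are inert.

**Step 17**
Reactants: **21**
Product: **22** target
Conditions: NaClO2, NaH2PO4, 2-methyl-2-butene, t-BuOH/H2O, rt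
Reagents that add atoms: NaClO2, [Na+].[O-]Cl=O
Why: Pinnick oxidation converts the aldehyde to the acid under mild conditions that leave the acetate, the alcohols, the THF and the C15=C16 alkene untouched.

## Compound list
1 | (R)-(+)-limonene | CC1=CC[C@@H](CC1)C(C)=C | starting material
2 | (4R)-limonene 1,2-epoxide | CC12OC1C[C@@H](CC2)C(C)=C | intermediate
3 | (R)-3-isopropenyl-6-oxoheptanal | O=CC[C@H](C(C)=C)CCC(C)=O | intermediate
4 | isopropenylmagnesium bromide | C=C(C)[Mg]Br | starting material
5 | 7-hydroxy-8-methyl-5-isopropenylnon-8-en-2-one (C13 epimers) | C=C(C)C(O)C[C@H](C(C)=C)CCC(C)=O | intermediate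
6 | TBDPS ether of 5 | C=C(C)C(O[Si](c1ccccc1)(c1ccccc1)C(C)(C)C)C[C@H](C(C)=C)CCC(C)=O | intermediate
7 | vinylmagnesium bromide | C=C[Mg]Br | starting material
8 | tertiary allylic alcohol (C4 epimers) | C=C(C)C(O[Si](c1ccccc1)(c1ccccc1)C(C)(C)C)C[C@H](C(C)=C)CCC(C)(O)C=C | intermediate
9 | 2-methoxypropene | COC(C)=C | starting material
10 | (E)-C4=C5 methyl ketone, TBDPS ether | C=C(C)C(O[Si](c1ccccc1)(c1ccccc1)C(C)(C)C)C[C@H](C(C)=C)CC/C(C)=C/CCC(C)=O | intermediate
11 | free C13 allylic alcohol | C=C(C)C(O)C[C@H](C(C)=C)CC/C(C)=C/CCC(C)=O | intermediate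
12 | ethyl vinyl ether | C=COCC | starting material
13 | (E,E)-keto-aldehyde | O=CCC/C(C)=C/C[C@H](C(C)=C)CC/C(C)=C/CCC(C)=O | intermediate
14 | macrocyclic (E,E)-diene diol (8R,9S) | C=C(C)[C@@H]1CC/C(C)=C/CC[C@@](C)(O)[C@@H](O)CC/C(C)=C/C1 | intermediate
15 | C9-OTBS ether of 14 | C=C(C)[C@@H]1CC/C(C)=C/CC[C@@](C)(O)[C@@H](O[Si](C)(C)C(C)(C)C)CC/C(C)=C/C1 | intermediate
16 | bis-epoxide (4R,5R,12R,13R) | C=C(C)[C@@H]1CC[C@@]2(C)O[C@@H]2CC[C@@](C)(O)[C@@H](O[Si](C)(C)C(C)(C)C)CC[C@@]2(C)O[C@@H]2C1 | intermediate
17 | cis-THF triol, C9-OTBS | C=C(C)[C@@H]1CC[C@@](C)(O)[C@@H]2CC[C@@](C)(O2)[C@@H](O[Si](C)(C)C(C)(C)C)CC[C@](C)(O)[C@H](O)C1 | intermediate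
18 | C13 acetate of 17 | C=C(C)[C@@H]1CC[C@@](C)(O)[C@@H]2CC[C@@](C)(O2)[C@@H](O[Si](C)(C)C(C)(C)C)CC[C@](C)(O)[C@H](OC(C)=O)C1 | intermediate
19 | isopropenyl THF-triol acetate | C=C(C)[C@@H]1CC[C@@](C)(O)[C@@H]2CC[C@@](C)(O2)[C@@H](O)CC[C@](C)(O)[C@H](OC(C)=O)C1 | intermediate
20 | allylic alcohol (C17-OH) | C=C(CO)[C@@H]1CC[C@@](C)(O)[C@@H]2CC[C@@](C)(O2)[C@@H](O)CC[C@](C)(O)[C@H](OC(C)=O)C1 | intermediate
21 | α-methylene aldehyde | C=C(C=O)[C@@H]1CC[C@@](C)(O)[C@@H]2CC[C@@](C)(O2)[C@@H](O)CC[C@](C)(O)[C@H](OC(C)=O)C1 | intermediate
22 | target | C=C(C(=O)O)[C@@H]1CC[C@@](C)(O)[C@@H]2CC[C@@](C)(O2)[C@@H](O)CC[C@](C)(O)[C@H](OC(C)=O)C1 | target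

**Total steps:** 17. **Longest linear sequence:** 17, from (R)-limonene.

**Three steps most likely to fail**
1. **Step 9 (SmI2 macrocyclic pinacol).** Yield and the C8/C9 diastereoselectivity are uncertain. Fallback: close the ring by an intramolecular McMurry coupling of **13** to the E-C8=C9 trisubstituted alkene (a cembrene-type triene), then oxygenate C8=C9 by epoxidation with C5-OH/C8-O ring closure.
2. **Step 11 (bis-epoxidation face selectivity).** Macrocycle control over four new centres may be poor. Fallback: install C12/C13 early by VO(acac)2-directed epoxidation of the 1,1-disubstituted allylic alcohol from step 3 followed by carbon-nucleophile epoxide opening, and form the THF by C8-OH displacement of a C5 secondary mesylate with inversion.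
3. **Step 6 (Saucy–Marbet).** The E/Z ratio at C4=C5 may be poor, and the tertiary allylic alcohol may ionise under acid. Fallback: build the E-C4=C5 alkene by HWE olefination of the methyl ketone, then reduce to the allylic alcohol, convert to the allylic bromide, and alkylate ethyl acetoacetate with decarboxylation to the C8 methyl ketone.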